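The numbering is that of the germacrane skeleton. Everything rests on cutting C7–C11 of the γ-lactone ring (O–C12–C11–C7–C6) after first adding a sacrificial C8–C11 bond. C7 lies between the oxygenated carbons C6 and C8, and C11 is α to the C12 carbonyl, so C7–C8–C11 is a latent donor–acceptor cyclopropane. The key step is an enantioselective copper-carbene [2+1] addition of ethyl diazoacetate to flat, achiral methyl 2-furoate. It closes this three-membered ring, makes C7–C11 and fixes C7, which then relays to C6. Ozonolysis, alkenylation and retro-aldol cleavage of C8–C11 unfold the trans-lactone. Methallylation, methylenation, acylation and metathesis to the Z-C1=C10 bond of the ten-membered ring finish the synthesis.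

Key step: step 1

Remark on the chemistry: ring atoms are C1–C10, C11/C12/C13 are the lactone α-carbon, carbonyl and methylene, and C14/C15 are the methyls on C10/C4; the target is read as 2R,6R,7R,8R,2′S with 4E and 1(10)Z; the (R,R)-ligand is taken to lead to the (1R,5R,6R) adduct.

Step 1
Reactants: 1 methyl furan-2-carboxylate; 2 ethyl diazoacetate
Product: 3 6-ethyl 3-methyl (1R,5R,6R)-2-oxabicyclo[3.1.0]hex-3-ene-3,6-dicarboxylate (exo ester)
Conditions: Cu(OTf)2 (1 mol %), 2,2′-(propane-2,2-diyl)bis[(4R)-4-isopropyl-4,5-dihydrooxazole] (1.2 mol %), PhNHNH2 (1 mol %), CH2Cl2, 0 °C, slow addition of 2 to excess 1; recrystallisation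
Reagents that add atoms: none
Why: PhNHNH2 reduces Cu(OTf)2 to the monovalent copper–bis(oxazoline) complex, which expels N2 from 2 and transfers the electrophilic carbene in a concerted, asynchronous [2+1] cycloaddition to one furan double bond (asymmetric cyclopropanation of furan-2-carboxylates, a known reaction type). The only ring closed is the three-membered ring C11–C7–C8, formed by suprafacial [2+1] addition in which C7–C11 (kept to the end) and C8–C11 (sacrificial) arise together. Selectivity is needed between the two furan double bonds; the ester on furan C2 deactivates and shields the adjacent bond, so only the distal enol-ether bond (future C7–C8) should react, and excess 1 suppresses a second addition. C7 and C8 are set by the enantioface choice of the C2-symmetric ligand, and C11 by the exo approach that keeps CO2Et away from the ring. Recrystallisation should raise the adduct to enantiopurity. Of the three new centres only C7 survives, and it later controls C6.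

Step 2
Reactants: 3 cyclopropane diester
Product: 5 methyl (1R,2R,3R)-2-(ethoxycarbonyl)-3-formylcyclopropyl oxalate, via secondary ozonide 4 (not isolated)
Conditions: O3, CH2Cl2, −78 °C; then Me2S, −78 °C to rt
Reagents that add atoms: ozone [O-][O+]=O
Why: Ozonolysis (Criegee mechanism) cleaves the remaining electron-rich enol-ether C=C, turning furan C3 into the C6 aldehyde and furan C2 into a methyl oxalyl ester on O8, without touching the cyclopropane centres.

Step 3
Reactants: 6 acrolein; 7 propargyl bromide
Product: 9 (±)-hex-1-en-5-yn-3-ol, via allenylzinc bromide 8 (not isolated)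
Conditions: Zn dust, THF/sat. aq. NH4Cl, 0 °C
Reagents that add atoms: none
Why: In this zinc Barbier propargylation the allenylzinc species adds through its γ-carbon to the aldehyde in 1,2-fashion to give the homopropargylic alcohol, and no stereocontrol is needed at this stage.

Step 4
Reactants: 9 (±)-hex-1-en-5-yn-3-ol
Product: 10 (R)-hex-1-en-5-yn-3-ol
Conditions: Ti(OiPr)4 (15 mol %), L-(+)-DIPT (18 mol %), t-BuOOH (0.6 equiv), 4 Å MS, CH2Cl2, −20 °C
Reagents that add atoms: none
Why: In the Sharpless kinetic resolution with L-(+)-DIPT the (S)-allylic alcohol is epoxidised much faster, so the (R)-enantiomer, which carries the future C2 centre, is left behind at slightly over half conversion.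

Step 5
Reactants: 10 (R)-hex-1-en-5-yn-3-ol
Product: 11 (R)-tert-butyl(hex-1-en-5-yn-3-yloxy)dimethylsilane
Conditions: TBSCl, imidazole, DMF, rt
Reagents that add atoms: tert-butyldimethylsilyl chloride CC(C)(C)[Si](C)(C)Cl
Why: Standard imidazole-promoted silylation masks the C2 hydroxyl for the organometallic and enolate steps and leaves the stereocentre untouched.

Step 6
Reactants: 11 silyl ether
Product: 13 (R,E)-tert-butyl[(6-iodo-5-methylhexa-1,5-dien-3-yl)oxy]dimethylsilane, via alkenyldimethylalane 12 (not isolated)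
Conditions: Me3Al (2.5 equiv), Cp2ZrCl2 (25 mol %), CH2Cl2, 0 °C to rt; then I2, THF, −30 °C
Reagents that add atoms: trimethylaluminium C[Al](C)C; iodine II
Why: Negishi zirconium-catalysed carboalumination adds Me and Al syn across the terminal alkyne (far faster than across the vinyl group) with Al at the terminus, and iodinolysis with retention gives the E-iodide that fixes the C4=C5 geometry.

Step 7
Reactants: 5 cyclopropane carbaldehyde; 13 alkenyl iodide
Product: 15 methyl (1R,2R,3S)-2-(ethoxycarbonyl)-3-[(1R,2E,5R)-5-(tert-butyldimethylsilyloxy)-1-hydroxy-3-methylhepta-2,6-dien-1-yl]cyclopropyl oxalate, via alkenylchromium dichloride 14 (not isolated)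
Conditions: CrCl2 (4 equiv), NiCl2 (2 mol %), DMF, rt
Reagents that add atoms: none
Why: In the Nozaki–Hiyama–Kishi coupling the alkenylchromium reagent forms with retention of the E geometry and adds only to the aldehyde among three ester groups, and Felkin–Anh attack anti to the oxygen-bearing cyclopropane carbon C8 should set 6R.

Step 8
Reactants: 15 cyclopropyl carbinol
Product: 18 (2R,3S)-2-[(1E,4R)-4-(tert-butyldimethylsilyloxy)-2-methylhexa-1,5-dien-1-yl]-5-oxooxolane-3-carbaldehyde (trans), via cyclopropanol 16 (not isolated), via hydroxy ester aldehyde 17 (not isolated)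
Conditions: Ba(OH)2·8H2O, MeOH, 0 °C
Reagents that add atoms: none
Why: Saponification of the oxalate frees the C8 cyclopropanol, whose push–pull retro-aldol opening cleaves the sacrificial C8–C11 bond to the C8 aldehyde and the C11H2–CO2Et arm, and the C6 hydroxyl then lactonises onto C12 so that C6 and C7, both untouched, end up trans, which is also the preferred arrangement at the epimerisable C7.

Step 9
Reactants: 18 lactone aldehyde
Product: 20 (4R,5R)-5-[(1E,4R)-4-(tert-butyldimethylsilyloxy)-2-methylhexa-1,5-dien-1-yl]-4-[(1R)-1-hydroxy-3-methylbut-3-en-1-yl]oxolan-2-one, via diisopinocampheylborinate 19 (not isolated)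
Conditions: (+)-Ipc2BOMe (from (−)-α-pinene), methallylMgCl, Et2O, −78 °C to rt; then 18, −78 °C; then pH 7 buffer, 30% H2O2, 0 °C
Reagents that add atoms: methallylmagnesium chloride C=C(C)C[Mg]Cl
Why: Brown asymmetric methallylboration through a closed chair transition state delivers the methallyl group to the aldehyde face that gives 8R, should override the modest opposite Felkin bias of C7, and leaves the lactone alone.

Step 10
Reactants: 20 hydroxy lactone
Product: 23 (4R,5R)-5-[(1E,4R)-4-(tert-butyldimethylsilyloxy)-2-methylhexa-1,5-dien-1-yl]-4-[(1R)-1-hydroxy-3-methylbut-3-en-1-yl]-3-methylideneoxolan-2-one, via Mannich base 21 (not isolated), via ammonium iodide 22 (not isolated)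
Conditions: LDA (2.3 equiv), THF, −78 °C; Me2N=CH2+ I−, −78 °C to rt; aq. work-up; MeI, MeOH, rt; aq. NaHCO3, CH2Cl2
Reagents that add atoms: Eschenmoser's salt C=[N+](C)C.[I-]
Why: Dianion formation (alkoxide plus lactone enolate), Mannich reaction, N-methylation and β-elimination make up the classical α-methylenation of a lactone and install C11=C13, where C11 ends sp2 so that no stereocontrol is needed.

Step 11
Reactants: 24 methyl (S)-3-hydroxy-2-methylpropanoate
Product: 25 methyl (S)-3-(tert-butyldimethylsilyloxy)-2-methylpropanoate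
Conditions: TBSCl, imidazole, CH2Cl2, rt
Reagents that add atoms: tert-butyldimethylsilyl chloride CC(C)(C)[Si](C)(C)Cl
Why: Standard silylation protects the primary hydroxyl, and the 2′S centre comes from the chiral pool.

Step 12
Reactants: 25 silyl ether ester
Product: 26 (S)-3-(tert-butyldimethylsilyloxy)-2-methylpropanoic acid
Conditions: LiOH, THF/H2O, 0 °C to rt; then 1 M HCl to pH 4
Reagents that add atoms: lithium hydroxide [Li+].[OH-]
Why: Mild saponification of the methyl ester should leave the silyl ether and the α-stereocentre intact.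

Step 13
Reactants: 23 hydroxy methylene lactone; 26 acid
Product: 27 C8 ester of 23 and 26 (2R,6R,7R,8R,2′S triene)
Conditions: DCC, DMAP (cat.), CH2Cl2, 0 °C to rt
Reagents that add atoms: none
Why: Steglich esterification acylates the only free hydroxyl (C8) with retention at C8, and carbodiimide activation should not epimerise C2′.

Step 14
Reactants: 27 triene ester
Product: 28 bis(tert-butyldimethylsilyl) ether of the target
Conditions: second-generation Hoveyda–Grubbs catalyst (10 mol %), toluene (1 mM), 80 °C
Reagents that add atoms: none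
Why: In this ring-closing metathesis ruthenium loads on the monosubstituted C1 vinyl group and closes onto the methallyl olefin held nearby by the trans-lactone; strain in a cyclodeca-1,5-diene that already holds the E-C4=C5 bond should favour Z-C1=C10, and the C4=C5 and C11=C13 olefins are poor metathesis partners.

Step 15
Reactants: 28 bis-silyl ether
Product: 29 target CNP0254953.1
Conditions: HF·pyridine, pyridine, THF, 0 °C to rt
Reagents that add atoms: none
Why: Buffered fluoride desilylation should free both hydroxyls without base-induced conjugate addition to the methylene lactone or acid-induced transannular cyclisation.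

Compound list
1 | methyl furan-2-carboxylate | COC(=O)c1ccco1 | starting material
2 | ethyl diazoacetate | CCOC(=O)C=[N+]=[N-] | starting material
3 | 6-ethyl 3-methyl (1R,5R,6R)-2-oxabicyclo[3.1.0]hex-3-ene-3,6-dicarboxylate | COC(=O)C1=C[C@@H]2[C@@H](C(=O)OCC)[C@@H]2O1 | intermediate
4 | secondary ozonide of 3 (cyclopropane centres as in 3) | COC(=O)C12OOC(O1)[C@@H]3[C@@H](C(=O)OCC)[C@@H]3O2 | intermediate
5 | methyl (1R,2R,3R)-2-(ethoxycarbonyl)-3-formylcyclopropyl oxalate | O=C[C@@H]1[C@@H](C(=O)OCC)[C@@H]1OC(=O)C(=O)OC | intermediate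
6 | acrolein | C=CC=O | starting material
7 | propargyl bromide | C#CCBr | starting material
8 | allenylzinc bromide | C=C=C[Zn]Br | intermediate
9 | (±)-hex-1-en-5-yn-3-ol | C#CCC(O)C=C | intermediate
10 | (R)-hex-1-en-5-yn-3-ol | C#CC[C@@H](O)C=C | intermediate
11 | (R)-tert-butyl(hex-1-en-5-yn-3-yloxy)dimethylsilane | C#CC[C@@H](O[Si](C)(C)C(C)(C)C)C=C | intermediate
12 | (R,E)-alkenyldimethylalane from 11 | C[Al](C)/C=C(\C)C[C@@H](O[Si](C)(C)C(C)(C)C)C=C | intermediate
13 | (R,E)-tert-butyl[(6-iodo-5-methylhexa-1,5-dien-3-yl)oxy]dimethylsilane | I/C=C(\C)C[C@@H](O[Si](C)(C)C(C)(C)C)C=C | intermediate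
14 | (R,E)-alkenylchromium dichloride from 13 | Cl[Cr](Cl)/C=C(\C)C[C@@H](O[Si](C)(C)C(C)(C)C)C=C | intermediate
15 | methyl (1R,2R,3S)-2-(ethoxycarbonyl)-3-[(1R,2E,5R)-5-(tert-butyldimethylsilyloxy)-1-hydroxy-3-methylhepta-2,6-dien-1-yl]cyclopropyl oxalate | O[C@H](/C=C(\C)C[C@@H](O[Si](C)(C)C(C)(C)C)C=C)[C@@H]1[C@@H](C(=O)OCC)[C@@H]1OC(=O)C(=O)OC | intermediate
16 | cyclopropanol from 15 (oxalate removed, centres as in 15) | O[C@H](/C=C(\C)C[C@@H](O[Si](C)(C)C(C)(C)C)C=C)[C@@H]1[C@@H](C(=O)OCC)[C@@H]1O | intermediate
17 | ethyl (3S,4R,5E,8R)-8-(tert-butyldimethylsilyloxy)-3-formyl-4-hydroxy-6-methyldeca-5,9-dienoate | O[C@H](/C=C(\C)C[C@@H](O[Si](C)(C)C(C)(C)C)C=C)[C@H](CC(=O)OCC)C=O | intermediate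
18 | (2R,3S)-2-[(1E,4R)-4-(tert-butyldimethylsilyloxy)-2-methylhexa-1,5-dien-1-yl]-5-oxooxolane-3-carbaldehyde | C1C(=O)O[C@H](/C=C(\C)C[C@@H](O[Si](C)(C)C(C)(C)C)C=C)[C@H]1C=O | intermediate
19 | diisopinocampheylborinate of 20 | C1C(=O)O[C@H](/C=C(\C)C[C@@H](O[Si](C)(C)C(C)(C)C)C=C)[C@H]1[C@H](OB([C@H]2C[C@H]3C[C@@H]([C@@H]2C)C3(C)C)[C@H]2C[C@H]3C[C@@H]([C@@H]2C)C3(C)C)CC(C)=C | intermediate
20 | (4R,5R)-5-[(1E,4R)-4-(tert-butyldimethylsilyloxy)-2-methylhexa-1,5-dien-1-yl]-4-[(1R)-1-hydroxy-3-methylbut-3-en-1-yl]oxolan-2-one | C1C(=O)O[C@H](/C=C(\C)C[C@@H](O[Si](C)(C)C(C)(C)C)C=C)[C@H]1[C@H](O)CC(C)=C | intermediate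
21 | 3-[(dimethylamino)methyl] derivative of 20 (C11 epimers) | CN(C)CC1C(=O)O[C@H](/C=C(\C)C[C@@H](O[Si](C)(C)C(C)(C)C)C=C)[C@H]1[C@H](O)CC(C)=C | intermediate
22 | trimethylammonium iodide from 21 | C[N+](C)(C)CC1C(=O)O[C@H](/C=C(\C)C[C@@H](O[Si](C)(C)C(C)(C)C)C=C)[C@H]1[C@H](O)CC(C)=C.[I-] | intermediate
23 | 3-methylidene derivative of 20 (2R,6R,7R,8R) | C=C1C(=O)O[C@H](/C=C(\C)C[C@@H](O[Si](C)(C)C(C)(C)C)C=C)[C@H]1[C@H](O)CC(C)=C | intermediate
24 | methyl (S)-3-hydroxy-2-methylpropanoate | COC(=O)[C@@H](C)CO | starting material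
25 | methyl (S)-3-(tert-butyldimethylsilyloxy)-2-methylpropanoate | COC(=O)[C@@H](C)CO[Si](C)(C)C(C)(C)C | intermediate
26 | (S)-3-(tert-butyldimethylsilyloxy)-2-methylpropanoic acid | OC(=O)[C@@H](C)CO[Si](C)(C)C(C)(C)C | intermediate
27 | C8 ester of 23 and 26 | C=C1C(=O)O[C@H](/C=C(\C)C[C@@H](O[Si](C)(C)C(C)(C)C)C=C)[C@H]1[C@H](OC(=O)[C@@H](C)CO[Si](C)(C)C(C)(C)C)CC(C)=C | intermediate
28 | bis(tert-butyldimethylsilyl) ether of the target (4E, 1(10)Z) | C=C1C(=O)O[C@@H]2/C=C(\C)C[C@@H](O[Si](C)(C)C(C)(C)C)/C=C(/C)C[C@@H](OC(=O)[C@@H](C)CO[Si](C)(C)C(C)(C)C)[C@@H]12 | intermediate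
29 | CNP0254953.1 | C=C1C(=O)O[C@@H]2/C=C(\C)C[C@@H](O)/C=C(/C)C[C@@H](OC(=O)[C@@H](C)CO)[C@@H]12 | target

Total step count: 15.
Longest linear sequence: 11 steps (steps 3–10 and 13–15).

Steps most likely to fail

1. Step 14. Oligomerisation may outrun closure of the strained ten-membered ring, the ruthenium carbene may be held back by chelation to the conjugated lactone or the C8 ester, or the new olefin may form with the wrong geometry. The fallback builds the carbocycle before the exocyclic methylene and the side chain are present. It sets out from 20. Ring-closing metathesis of this leaner diene would give the macrocyclic saturated hydroxy lactone F1. α-Methylenation as in step 10 would pass through the macrocyclic Mannich base F2 and the macrocyclic ammonium iodide F3 to the macrocyclic hydroxy methylene lactone F4. Steglich acylation with 26 comes back to the route at 28.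

2. Step 7. Facial selectivity at C6 may be poor under chromium conditions, and the oxalyl group may migrate from O8 to the new alkoxide. The fallback moves the control of C6 from the C–C bond formation to a catalyst-controlled hydride delivery. It sets out from 15 (as an epimer mixture). Dess–Martin oxidation would give the cyclopropyl alkenyl ketone F5. Corey–Bakshi–Shibata reduction, with the oxazaborolidine enantiomer matched to the 6R carbinol, comes back to the route at 15.

3. Step 9. Selectivity may erode because reagent and substrate bias are mismatched, and the α-centre of the aldehyde may epimerise during a slow addition. The fallback uses the substrate bias and inverts afterwards. It sets out from 18. Hosomi–Sakurai addition of methallyltrimethylsilane (BF3·OEt2, CH2Cl2, −78 °C) should follow the Felkin–Anh sense and give the 8S hydroxy lactone F6. α-Methylenation as in step 10 would pass through the 8S Mannich base F7 and the 8S ammonium iodide F8 to the 8S hydroxy methylene lactone F9. Mitsunobu esterification with 26 (PPh3, DIAD) inverts C8 while it installs the side chain, and comes back to the route at 27.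

Further compounds
F1 | step 14 | macrocyclic saturated hydroxy lactone (C2 silyl ether, free C8 hydroxyl) | C1C(=O)O[C@@H]2/C=C(\C)C[C@@H](O[Si](C)(C)C(C)(C)C)/C=C(/C)C[C@@H](O)[C@@H]12
F2 | step 14 | macrocyclic Mannich base (C11 epimers) | CN(C)CC1C(=O)O[C@@H]2/C=C(\C)C[C@@H](O[Si](C)(C)C(C)(C)C)/C=C(/C)C[C@@H](O)[C@@H]12
F3 | step 14 | macrocyclic ammonium iodide | C[N+](C)(C)CC1C(=O)O[C@@H]2/C=C(\C)C[C@@H](O[Si](C)(C)C(C)(C)C)/C=C(/C)C[C@@H](O)[C@@H]12.[I-]
F4 | step 14 | macrocyclic hydroxy methylene lactone | C=C1C(=O)O[C@@H]2/C=C(\C)C[C@@H](O[Si](C)(C)C(C)(C)C)/C=C(/C)C[C@@H](O)[C@@H]12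
F5 | step 7 | cyclopropyl alkenyl ketone (C6 ketone of 15) | O=C(/C=C(\C)C[C@@H](O[Si](C)(C)C(C)(C)C)C=C)[C@@H]1[C@@H](C(=O)OCC)[C@@H]1OC(=O)C(=O)OC
F6 | step 9 | 8S hydroxy lactone (C8 epimer of 20) | C1C(=O)O[C@H](/C=C(\C)C[C@@H](O[Si](C)(C)C(C)(C)C)C=C)[C@H]1[C@@H](O)CC(C)=C
F7 | step 9 | 8S Mannich base (C11 epimers) | CN(C)CC1C(=O)O[C@H](/C=C(\C)C[C@@H](O[Si](C)(C)C(C)(C)C)C=C)[C@H]1[C@@H](O)CC(C)=C
F8 | step 9 | 8S ammonium iodide | C[N+](C)(C)CC1C(=O)O[C@H](/C=C(\C)C[C@@H](O[Si](C)(C)C(C)(C)C)C=C)[C@H]1[C@@H](O)CC(C)=C.[I-]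
F9 | step 9 | 8S hydroxy methylene lactone (C8 epimer of 23) | C=C1C(=O)O[C@H](/C=C(\C)C[C@@H](O[Si](C)(C)C(C)(C)C)C=C)[C@H]1[C@@H](O)CC(C)=C
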